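The runs are calculated for substances that don't exist.

Follow one G through the flask and ask what it ends as.

| flask | G | Z | remark | time |
|---|---|---|---|---|
| birch | 0.055 M | 0.056 mol% | run made earlier |  |
| maple | 0.077 M | 0.056 mol% | run made earlier |  |
| alder | 0.12 M | 0.056 mol% | run made earlier |  |
| oak | 0.055 M | 0.11 mol% | run made earlier |  |
| summer | 0.055 M | 0.056 mol% | one stirred flow tank at steady state, fed with the mixture as stated, mean residence time 6.0 h |  |
| dawn | 0.055 M | 0.056 mol% | one stirred flow tank at steady state, fed with the mixture as stated, mean residence time 30.0 h |  |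
| midnight | 0.055 M | 0.056 mol% | everything together in a closed stirred flask, run for 6.0 h | 6.0 h |
| winter | 0.055 M (fed, over 4.80 h) | 0.056 mol% | all but G at the start; G goes in evenly over 4.80 h, the run ends at 6.0 h | 6.0 h |

| run | time / h | L / % | G / % |
|---|---|---|---|
| birch | 0.667 | 13.4 | 79.5 |
| birch | 1.33 | 20.1 | 63.2 |
| birch | 2.00 | 22.3 | 50.1 |
| birch | 2.50 | 22.9 | 47.0 |
| birch | 3.00 | 22.6 | 41.7 |
| birch | 4.00 | 24.3 | 32.1 |
| maple | 0.833 | 19.3 | 69.1 |
| maple | 1.50 | 25.2 | 54.9 |
| maple | 2.50 | 25.9 | 42.1 |
| maple | 3.00 | 27.1 | 37.5 |
| maple | 4.00 | 25.7 | 30.8 |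
| maple | 5.00 | 26.7 | 24.5 |
| alder | 0.333 | 15.5 | 81.0 |
| alder | 1.00 | 27.7 | 59.5 |
| alder | 1.50 | 29.4 | 50.9 |
| alder | 2.50 | 32.6 | 38.8 |
| alder | 4.00 | 30.9 | 28.0 |
| alder | 5.00 | 28.9 | 22.0 |
| oak | 1.00 | 24.9 | 60.5 |
| oak | 2.00 | 30.0 | 43.1 |
| oak | 3.00 | 29.6 | 34.0 |
| oak | 4.00 | 30.0 | 28.0 |
| oak | 5.00 | 27.5 | 20.0 |

(readings scatter by 1 percentage point)

- the stated concentrations are those of everything mixed, before any reaction; amounts are the same in each set-up
- the feed brings no volume worth counting
- the earlier runs were made in a closed, stirred flask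

- the set-up with the highest amount of L at the outlet or at the end, in percent of the G put in ("none" if the first two lie within 2 percentage points) (summer / dawn / midnight / winter / none)
- amount of L at the outlet or at the end, in percent of the G put in, summer
- amount of L at the outlet or at the end, in percent of the G put in, dawn
- amount of L at the outlet or at the end, in percent of the G put in, midnight
- amount of L at the outlet or at the end, in percent of the G put in, winter

I build midnight on birch, which has the same charge, one process at a time. With the main step alone, every G lost becomes L. Birch's first reading gives a pseudo-first-order constant of 0.344 h⁻¹, so midnight would hold 87.3% L at 6.0 h.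

Now add the fork. At that first birch reading, 65.4% of the G lost stands as L (a selectivity, read with the scatter of the readings), and this cuts my number to 57.1%.

Then add the rest, which I read as Z fading and L decaying. From 2.00 h to 4.00 h in birch, G falls 18 percentage points but L rises 2 points. G's tail there runs at 0.223 h⁻¹, so I expect 20.6% G in midnight at the end.

Alder's late G decay, 0.227 h⁻¹, is close to birch's, so I borrow its late balance: after 2.50 h, each G lost costs 22.0% of a G's worth of L. Starting from birch's last reading, I reckon midnight ends at 21.8% L. So my estimate of the L standing per G lost by that moment is 27.4%, and I call this the keep chance.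

The forecast gives 14.5% for summer, 6.5% for dawn, 23% for midnight and 15.5% for winter, with midnight best; of winter it says “G arrives after Z has faded”. Its midnight stands 1.2 points above mine.

The flask gives 14.8% for summer, 7.41% for dawn, 21.2% for midnight and 12.5% for winter. So midnight leads summer by 6.4 points, more than the margin, and the forecast stands within its tolerance.

    G + Z → Z + L (k = 2.80 M⁻¹ s⁻¹)
    G → X (k = 4.40 × 10⁻⁵ s⁻¹)
    2 Z → E (k = 4.50 M⁻¹ s⁻¹)
    L ⇌ J (K = 3.70, k = 3.50 × 10⁻⁵ s⁻¹)

In midnight, G to L over Z has 57% of its turnover up to 6.0 h behind it by 1.20 h, and Z is down to 25.0% of its charge at 3.00 h, when L to J has 46% of its turnover up to 6.0 h behind it. Each step taken net, L is made 2.14 times as fast as it is used at 1.93 h, but 0.428 times at 6.00 h, and midnight's keep chance ends at 26.9%. Winter has lost 53.3% of its G, my 27.4% on that gives 14.6%, and winter holds 12.5%.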